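**Retrosynthetic overview**
1. Target ⇒ ester C–O bond (14-methylpentadecanoic acid + C1′ carbinol) and two protecting groups; the C1′ centre ⇐ chelation-controlled reduction of a C1′ ketone by the neighbouring C3′ oxygen.
2. Key disconnection C1′–C2′: ketone ⇒ bis-oxazole carboxylic acid (acyl donor) + primary C2′ radical, released photochemically by C1–C2 β-scission of an anomeric N-alkoxyphthalimide of 2-deoxy-L-fucose; the excised C1 stays on O5′ as a formate protecting group.
3. Radical precursor ⇒ 3,4-O-isopropylidene-L-fucal ⇒ L-fucose, which supplies C3′, C4′ and C5′.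
4. Bis-oxazole acid ⇒ CH2–C5 Suzuki disconnection between two purchased oxazoles.
5. Ring order: no ring of the target is built (both oxazoles are bought); only a temporary dioxolane is made in step 2 and removed in step 8.

Assumption: compounds 8, 9 and 16 are purchased; side-chain carbons are called C1′ (acyloxy carbon) to C6′ (methyl), sugar carbons C1 to C6, and the acyl chain of the SMILES is read as 14-methylpentadecanoyl.

**Step 1**
Reactants: 1 L-fucose
Product: 4 3,4-di-O-acetyl-L-fucal, via fucose tetraacetate 2 (not isolated), via acetobromofucose 3 (not isolated)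
Conditions: Ac2O, 33% HBr/AcOH, 0 °C to rt; then Zn dust, CuSO4·5H2O (cat.), NaOAc, AcOH/H2O, 0 °C to rt
Reagents that add atoms: acetic anhydride CC(=O)OC(C)=O
Why: One-pot peracetylation, anomeric bromination and zinc-mediated reductive 1,2-elimination (Fischer–Zach glycal synthesis) removes the C2 oxygen while the C3, C4 and C5 stereocentres of the sugar are carried over untouched.

**Step 2**
Reactants: 4 3,4-di-O-acetyl-L-fucal
Product: 6 3,4-O-isopropylidene-L-fucal, via L-fucal 5 (not isolated)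
Conditions: K2CO3 (0.1 equiv), MeOH, rt; filter, evaporate; then Me2C(OMe)2, PPTS (0.2 equiv), acetone, 0 °C to rt; Et3N
Reagents that add atoms: 2,2-dimethoxypropane COC(C)(C)OC
Why: Base-catalysed transesterification (Zemplén type) frees the cis-3,4-diol, which closes to the cis-fused dioxolane by mild transacetalisation under PPTS, an acid too weak to add methanol to the enol ether, and no stereocentre is touched.

**Step 3**
Reactants: 6 3,4-O-isopropylidene-L-fucal
Product: 7 N-[(2-deoxy-3,4-O-isopropylidene-L-fucopyranosyl)oxy]phthalimide (anomeric mixture)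
Conditions: N-hydroxyphthalimide (1.2 equiv), PPh3·HBr (5 mol%), THF/CH2Cl2, rt
Reagents that add atoms: N-hydroxyphthalimide O=C1c2ccccc2C(=O)N1O
Why: Acid-catalysed Markovnikov addition of the acidic N–OH across the glycal enol ether (the reaction that gives the tetrahydropyranyl ether of N-hydroxyphthalimide from dihydropyran) installs a redox-active alkoxyl-radical precursor, and the anomeric configuration is irrelevant because that carbon is excised in step 5.

**Step 4**
Reactants: 8 methyl 2-(chloromethyl)-1,3-oxazole-4-carboxylate; 9 5-(4,4,5,5-tetramethyl-1,3,2-dioxaborolan-2-yl)-2-(triisopropylsilyl)-1,3-oxazole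
Product: 12 2-(1,3-oxazol-5-ylmethyl)-1,3-oxazole-4-carboxylic acid, via silylated bis-oxazole methyl ester 10 (not isolated), via lithium carboxylate 11 (not isolated)
Conditions: PdCl2(dppf) (5 mol%; dppf = 1,1′-bis(diphenylphosphino)ferrocene), K3PO4, 1,4-dioxane/H2O (10:1), 80 °C; then LiOH·H2O, THF/H2O, rt; wash with EtOAc; then 1 M HCl to pH 2, rt
Reagents that add atoms: lithium hydroxide [Li+].[OH-]
Why: An sp3–sp2 Suzuki–Miyaura coupling of the activated heterobenzylic chloride with the C2-blocked oxazol-5-yl boronate joins the two rings, saponification gives the carboxylate (purified by the basic wash), and acidification both protonates it and protodesilylates the labile oxazole C2–Si bond.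

**Step 5**
Reactants: 7 N-[(2-deoxy-3,4-O-isopropylidene-L-fucopyranosyl)oxy]phthalimide; 12 2-(1,3-oxazol-5-ylmethyl)-1,3-oxazole-4-carboxylic acid
Product: 14 (1S)-1-[(4R,5S)-2,2-dimethyl-5-{2-oxo-2-[2-(1,3-oxazol-5-ylmethyl)-1,3-oxazol-4-yl]ethyl}-1,3-dioxolan-4-yl]ethyl formate, via mixed tert-butyl carbonic anhydride 13 (not isolated)
Conditions: 12 (1.5 equiv), Boc2O (1.6 equiv), MgCl2 (1.5 equiv), THF/DMA (1:1), rt, 1 h; then 7 (1.0 equiv), NiBr2·CH3OCH2CH2OCH3 (10 mol%), 4,4′-di-tert-butyl-2,2′-bipyridine (12 mol%), 4CzIPN (2 mol%), Hantzsch ester (1.5 equiv), 450 nm LEDs, 25 °C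
Reagents that add atoms: none
Why: Proposed new method: a nickel/photoredox deformylative ring-opening acylation in which the photocatalyst, reduced by Hantzsch ester under blue light, transfers an electron to the Mg2+-activated N-alkoxyphthalimide 7, N–O cleavage gives the anomeric alkoxyl radical, its C1–C2 β-scission (Suárez-type fragmentation driven by formation of the formate C=O) releases the primary C2′ radical with O5′ capped as a formate, and meanwhile zerovalent nickel inserts into the acyl C–O bond of 13 so that the divalent acyl-nickel traps the radical and reductively eliminates from the trivalent state to forge the C1′–C2′ bond; no stereocentre is formed or disturbed (the radical carbon is a CH2 and the adjacent C3′–O bond does not fragment), and the closest known reaction types are nickel-catalysed reductive acyl–alkyl coupling of in-flask mixed anhydrides with alkyl halides or redox-active esters and nickel/photoredox arylation of N-alkoxyphthalimides after β-scission, neither of which has been shown for an anomeric N-alkoxyphthalimide with an acyl partner.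

**Step 6**
Reactants: 14 (1S)-1-[(4R,5S)-2,2-dimethyl-5-{2-oxo-2-[2-(1,3-oxazol-5-ylmethyl)-1,3-oxazol-4-yl]ethyl}-1,3-dioxolan-4-yl]ethyl formate
Product: 15 (1S)-1-[(4R,5S)-5-{(2R)-2-hydroxy-2-[2-(1,3-oxazol-5-ylmethyl)-1,3-oxazol-4-yl]ethyl}-2,2-dimethyl-1,3-dioxolan-4-yl]ethyl formate
Conditions: Zn(BH4)2 (0.2 M in Et2O, 2 equiv), CH2Cl2/Et2O, −78 to −40 °C; then H2O
Reagents that add atoms: none
Why: In this chelation-controlled reduction zinc bridges the ketone oxygen and the β-alkoxy oxygen O3′ of the dioxolane in a six-membered chelate and hydride is delivered axially to the chair-like chelate, which sets the 1,3-syn (1′R) carbinol under control of the fucose-derived C3′ centre, while the formate is not reduced at this temperature.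

**Step 7**
Reactants: 15 (1S)-1-[(4R,5S)-5-{(2R)-2-hydroxy-2-[2-(1,3-oxazol-5-ylmethyl)-1,3-oxazol-4-yl]ethyl}-2,2-dimethyl-1,3-dioxolan-4-yl]ethyl formate; 16 14-methylpentadecanoic acid
Product: 17 (1R)-2-{(4S,5R)-5-[(1S)-1-(formyloxy)ethyl]-2,2-dimethyl-1,3-dioxolan-4-yl}-1-[2-(1,3-oxazol-5-ylmethyl)-1,3-oxazol-4-yl]ethyl 14-methylpentadecanoate
Conditions: DIC (1.5 equiv), DMAP (0.2 equiv), CH2Cl2, 0 °C to rt
Reagents that add atoms: none
Why: Steglich esterification acylates the only free hydroxyl with retention at C1′, the formate and the acetonide being inert to carbodiimide and DMAP.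

**Step 8**
Reactants: 17 (1R)-2-{(4S,5R)-5-[(1S)-1-(formyloxy)ethyl]-2,2-dimethyl-1,3-dioxolan-4-yl}-1-[2-(1,3-oxazol-5-ylmethyl)-1,3-oxazol-4-yl]ethyl 14-methylpentadecanoate
Product: 19 (1R,3S,4R,5S)-3,4,5-trihydroxy-1-[2-(1,3-oxazol-5-ylmethyl)-1,3-oxazol-4-yl]hexyl 14-methylpentadecanoate, via hydroxy acetonide 18 (not isolated)
Conditions: KHCO3 (0.3 equiv), MeOH, 0 °C; evaporate; then AcOH/H2O (4:1), 45 °C
Reagents that add atoms: none
Why: Base-catalysed methanolysis removes the formate far faster than it attacks the hindered secondary fatty ester (O3′ is still masked, so no acyl shift is possible), and acid-catalysed acetal hydrolysis in aqueous acetic acid then frees the 3′,4′-diol without cleaving the ester or touching any stereocentre.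

**Compound list**
1 | L-fucose (6-deoxy-L-galactopyranose) | OC1[C@@H](O)[C@H](O)[C@H](O)[C@H](C)O1 | starting material
2 | 1,2,3,4-tetra-O-acetyl-L-fucopyranose (anomeric mixture) | CC(=O)OC1[C@@H](OC(C)=O)[C@H](OC(C)=O)[C@H](OC(C)=O)[C@H](C)O1 | intermediate
3 | 2,3,4-tri-O-acetyl-α-L-fucopyranosyl bromide | Br[C@H]1[C@@H](OC(C)=O)[C@H](OC(C)=O)[C@H](OC(C)=O)[C@H](C)O1 | intermediate
4 | 3,4-di-O-acetyl-L-fucal | C1=C[C@H](OC(C)=O)[C@H](OC(C)=O)[C@H](C)O1 | intermediate
5 | L-fucal | C1=C[C@H](O)[C@H](O)[C@H](C)O1 | intermediate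
6 | 3,4-O-isopropylidene-L-fucal | C1=C[C@@H]2OC(C)(C)O[C@@H]2[C@H](C)O1 | intermediate
7 | N-[(2-deoxy-3,4-O-isopropylidene-L-fucopyranosyl)oxy]phthalimide (anomeric mixture) | O=C1c2ccccc2C(=O)N1OC3C[C@@H]4OC(C)(C)O[C@@H]4[C@H](C)O3 | intermediate
8 | methyl 2-(chloromethyl)-1,3-oxazole-4-carboxylate | COC(=O)c1coc(CCl)n1 | starting material
9 | 5-(4,4,5,5-tetramethyl-1,3,2-dioxaborolan-2-yl)-2-(triisopropylsilyl)-1,3-oxazole | CC(C)[Si](C(C)C)(C(C)C)c1ncc(o1)B1OC(C)(C)C(C)(C)O1 | starting material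
10 | methyl 2-{[2-(triisopropylsilyl)-1,3-oxazol-5-yl]methyl}-1,3-oxazole-4-carboxylate | COC(=O)c1coc(Cc2cnc(o2)[Si](C(C)C)(C(C)C)C(C)C)n1 | intermediate
11 | lithium 2-{[2-(triisopropylsilyl)-1,3-oxazol-5-yl]methyl}-1,3-oxazole-4-carboxylate | [Li+].[O-]C(=O)c1coc(Cc2cnc(o2)[Si](C(C)C)(C(C)C)C(C)C)n1 | intermediate
12 | 2-(1,3-oxazol-5-ylmethyl)-1,3-oxazole-4-carboxylic acid | OC(=O)c1coc(Cc2cnco2)n1 | intermediate
13 | tert-butyl carbonic 2-(1,3-oxazol-5-ylmethyl)-1,3-oxazole-4-carboxylic anhydride | CC(C)(C)OC(=O)OC(=O)c1coc(Cc2cnco2)n1 | intermediate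
14 | (1S)-1-[(4R,5S)-2,2-dimethyl-5-{2-oxo-2-[2-(1,3-oxazol-5-ylmethyl)-1,3-oxazol-4-yl]ethyl}-1,3-dioxolan-4-yl]ethyl formate | O=C(C[C@@H]1OC(C)(C)O[C@@H]1[C@H](C)OC=O)c1coc(Cc2cnco2)n1 | intermediate
15 | (1S)-1-[(4R,5S)-5-{(2R)-2-hydroxy-2-[2-(1,3-oxazol-5-ylmethyl)-1,3-oxazol-4-yl]ethyl}-2,2-dimethyl-1,3-dioxolan-4-yl]ethyl formate | O[C@H](C[C@@H]1OC(C)(C)O[C@@H]1[C@H](C)OC=O)c1coc(Cc2cnco2)n1 | intermediate
16 | 14-methylpentadecanoic acid (isopalmitic acid) | CC(C)CCCCCCCCCCCCC(=O)O | starting material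
17 | (1R)-2-{(4S,5R)-5-[(1S)-1-(formyloxy)ethyl]-2,2-dimethyl-1,3-dioxolan-4-yl}-1-[2-(1,3-oxazol-5-ylmethyl)-1,3-oxazol-4-yl]ethyl 14-methylpentadecanoate | CC(C)CCCCCCCCCCCCC(=O)O[C@H](C[C@@H]1OC(C)(C)O[C@@H]1[C@H](C)OC=O)c1coc(Cc2cnco2)n1 | intermediate
18 | (1R)-2-{(4S,5R)-5-[(1S)-1-hydroxyethyl]-2,2-dimethyl-1,3-dioxolan-4-yl}-1-[2-(1,3-oxazol-5-ylmethyl)-1,3-oxazol-4-yl]ethyl 14-methylpentadecanoate | CC(C)CCCCCCCCCCCCC(=O)O[C@H](C[C@@H]1OC(C)(C)O[C@@H]1[C@H](C)O)c1coc(Cc2cnco2)n1 | intermediate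
19 | (1R,3S,4R,5S)-3,4,5-trihydroxy-1-[2-(1,3-oxazol-5-ylmethyl)-1,3-oxazol-4-yl]hexyl 14-methylpentadecanoate (CNP0273575.1) | CC(C)CCCCCCCCCCCCC(=O)O[C@H](C[C@H](O)[C@H](O)[C@H](C)O)c1coc(Cc2cnco2)n1 | target

**Count**
Total steps: 8. Longest linear sequence: 7 (steps 1, 2, 3, 5, 6, 7, 8 from L-fucose); step 4 is the convergent branch.

**Three steps most likely to fail**

Step 5 (the proposed new coupling). The risks are mismatched rates of radical release and acyl-nickel formation, reduction of the primary radical by Hantzsch ester, and β-alkoxy elimination from an alkyl-nickel species. The fallback uses known chemistry, sets out from 6 and comes back at 14. Acid-catalysed hydration of 6 (PPh3·HBr cat., THF/H2O, rt) gives the lactol 2-deoxy-3,4-O-isopropylidene-L-fucopyranose F1. The Suárez fragmentation of its anomeric alkoxyl radical (PhI(OAc)2, I2, CH2Cl2, visible light, rt) gives the primary iodide (1S)-1-[(4R,5R)-5-(iodomethyl)-2,2-dimethyl-1,3-dioxolan-4-yl]ethyl formate F2. A nickel-catalysed reductive acyl–alkyl coupling of this iodide with acid 12, activated in the flask as 13 (Boc2O, MgCl2, NiBr2·CH3OCH2CH2OCH3, 4,4′-di-tert-butyl-2,2′-bipyridine, Zn dust, THF/DMA, rt), then gives 14.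

Step 6 (syn-selective reduction). The oxazole nitrogen can compete with O3′ for zinc and erode the chelate-derived selectivity.

Step 4 (sp3–sp2 Suzuki coupling). The chloromethyl oxazole can hydrolyse and the oxazolyl boronate can protodeboronate under aqueous base. The fallback reverses the polarity, sets out from 8 and comes back at 12. Zinc insertion into 8 (Zn dust, LiCl, THF, 25 °C) gives {[4-(methoxycarbonyl)-1,3-oxazol-2-yl]methyl}zinc chloride F3. Negishi coupling with purchased 5-bromo-1,3-oxazole (Pd(PPh3)4, THF, 50 °C) gives methyl 2-(1,3-oxazol-5-ylmethyl)-1,3-oxazole-4-carboxylate F4. Saponification (LiOH·H2O, THF/H2O, then 1 M HCl) gives 12.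

**Further compounds**
F1 | step 5 | 2-deoxy-3,4-O-isopropylidene-L-fucopyranose | OC1C[C@@H]2OC(C)(C)O[C@@H]2[C@H](C)O1
F2 | step 5 | (1S)-1-[(4R,5R)-5-(iodomethyl)-2,2-dimethyl-1,3-dioxolan-4-yl]ethyl formate | IC[C@@H]1OC(C)(C)O[C@@H]1[C@H](C)OC=O
F3 | step 4 | {[4-(methoxycarbonyl)-1,3-oxazol-2-yl]methyl}zinc chloride | COC(=O)c1coc(C[Zn]Cl)n1
F4 | step 4 | methyl 2-(1,3-oxazol-5-ylmethyl)-1,3-oxazole-4-carboxylate | COC(=O)c1coc(Cc2cnco2)n1
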